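I start with an easy step: in the green flask I take the target made per minute over the last two gaps between readings, and treat what comes after 120 min as a small correction to the last reading.

in all of them: free enzyme 2.1 µM

|  | starting material | temperature | remark | time |
|---|---|---|---|---|
| green | 21 mM | 25 °C | the very flask that is asked about, followed so far |  |
| blue | 42 mM | 10 °C | run made earlier |  |
| flask | 21 mM | 25 °C |  | 3.0 h |

- green (time / min: target / %): 8.00: 15.2; 15.0: 24.9; 30.0: 38.6; 60.0: 49.3; 120: 55.4
- blue (time / min: target / %): 6.00: 3.7; 12.0: 5.9; 20.0: 10.0; 25.0: 12.3; 30.0: 14.6

(each reading ± 0.3 percentage points)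

- dawn: change nothing and wait 6.0 h more
- winter: at 3.0 h raise the temperature by 20 K, then wait 6.0 h
- autumn: at 3.0 h add free enzyme, 100 % of the amount charged, then wait 6.0 h
- noon: at 3.0 h take out 90 % of the target then present, then wait 6.0 h

- what is taken out of target is counted as made
- additions bring no volume worth counting

- target, in percent of the starting material first charged, at 3.0 h
- which option adds most target ("none" when 2 percentage points or less is all one gets) (dawn / winter / autumn / noon / none)
- target present, with what was taken out counted in, in percent of the starting material first charged, after winter
- target present, with what was taken out counted in, in percent of the starting material first charged, after noon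

Between those gaps the rate shrinks by a factor e every 35.9 min, which I call its fading time. A rate that keeps fading this way still has rate times fading time to give, so I reckon the green flask has 1.6 percentage points to come after its last reading of 55.4 %. That makes a lifetime output 12.0 mM, the enzyme's total turnover counted in mM of target. Counting the tail up to 3.0 h, my own reckoning is 56.7 %.

The forecast says 55.8 %, lower than mine, with 55.9 % after winter, 55.9 % after noon and autumn as the best option, on the ground that “Waiting, heating or removing target then adds almost nothing”.

The green flask gives 56.9 % at 3.0 h, 57.1 % after winter and 57.6 % after noon. Dawn adds 0.51 points, winter 0.16 points, noon 0.64 points and autumn 6.2 points, so autumn is the best option.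

    free enzyme → unfolded enzyme (k = 3.40 × 10⁻⁶ s⁻¹, Ea = 183 kJ mol⁻¹)
    starting material + free enzyme → target + free enzyme, rate k2*[starting material]*[free enzyme]/(1 + ([starting material]/Km2) + ([target]/Kp2)) (14.0 mM, 34.0 mM, k = 450 M⁻¹ s⁻¹, Ea = 43.0 kJ mol⁻¹)
    free enzyme → spent catalyst (k = 3.00 × 10⁻⁴ s⁻¹, Ea = 88.0 kJ mol⁻¹)
    2 starting material → self-condensation product (k = 0.0100 M⁻¹ s⁻¹, Ea = 47.0 kJ mol⁻¹)
    (constants at 25 °C)

Left for 1800 min, the green flask holds 12.1 mM of target, against my output of 12.0 mM. At 180 min the green flask has 3.78 % of the enzyme charged still free and 95.1 % as spent catalyst, and that conversion is a reason for autumn's gain: in the run without it, autumn brings 0.084 points instead of 6.2 points. Self-condensation takes starting material too, but 82 % of its turnover up to 3.0 h lies behind it at 36.0 min, before the last reading, so the green readings already carry this loss.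

In the neighbour flask with 36 mM of starting material, the same output gives 33.3 %. The computed result at 3.0 h is 41.7 %, or 15.0 mM, more than 12.0 mM.

The earlier runs and the new flask stem from a simulated flask for an exercise.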